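Assumption: carotenoid numbering is used for positions (ring C1–C6, chain C7–C15, then C15'–C7' towards the ketone), and the SMILES is read as all-E with (R) configuration at the carbinol carbon C3.

## The problem

Target 20 is a C31 apocarotenoid. A cyclohexene ring (C1 gem-dimethyl, C3 hydroxyl, C5 methyl) is bound at its fully substituted vinylic carbon C6 to the C7≡C8 triple bond, which runs into a heptaene (C9=C10 to C10'=C9', methyls on C9, C13, C13', C9') ending in the methyl ketone C8'(=O)–C7'H3. No ring has to be closed and there is one stereocentre; the work is to join a 22-carbon chain at the right places, keep seven double bonds E, and give two different ends to a chain whose middle (C12–C12') is the C2-symmetric unit of dialdehyde 11. The weak point of the geometry is C9=C10: the neighbouring alkyne is slim, so the 9Z isomer should be about as stable as 9E and cannot be cured by a final equilibration, and any ylide or carbanion at C11 is conjugated with this bond and, through it, propargylic. The stereocentre C3 (R) is remote from the chain; it controls nothing and nothing controls it, and its two CH2 neighbours differ only one atom further out (sp2 C5 against quaternary C1), which an enzyme reads well and a small reagent poorly. The C6–C7 bond is the most hindered in the molecule, yet two features make it the place for a late union: the ketone corresponding to C6 can enolise only towards C5 because C1 is quaternary, so a single enol triflate (7) exists, and C7 is sp-hybridised, so a terminal alkyne (19) can be coupled there without creating or touching a stereo element. Sensitive groups are the polyene (light, oxygen, acid, iodine, heat), the terminal alkyne of late intermediates (oxidative dimerisation), the enolisable methyl ketone (strong base) and the homoallylic alcohol (must not be sulfonylated).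

## Retrosynthesis

**C6–C7 (20 ⇒ 7 + 19).** The sp2–sp bond between the ring and the chain is cut last. Cutting C8–C9 instead would need a stereodefined trisubstituted alkenyl halide at the end of a polyene; cutting C11=C12 with the ring in place puts an ylide next to C9=C10 in the most valuable fragment (Alternative 1). The cut leaves an achiral C22 heptaenynone 19, in which every double bond is already fixed, and a C9 ring triflate 7 that carries the only stereocentre. The forward reaction must couple at a carbon flanked by C1 (quaternary) and C5 (methyl-bearing), tolerate a free hydroxyl, a methyl ketone and a heptaene, and outrun alkyne homocoupling.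

**Triflate and C3 (7 ⇒ 6 ⇒ 4 ⇒ 3 ⇒ 1).** The C6–O bond of 7 comes from the ketone of 4 through enolate 5; the quaternary C2 of 4 leaves only one direction of enolisation. The free hydroxyl of 7 is unmasked before the coupling (6 ⇒ 7), so that nothing has to be done to the polyene afterwards. The C3 stereocentre is traced to the two-enzyme reduction of achiral ketoisophorone 1 via 2 to 3. This is preferred over a chemical asymmetric reduction, because the ketone is flanked by two methylene groups. The second stereocentre of 3 need not be controlled, since it is erased in 6.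

**C11'=C12' (19 ⇒ 13 + 17).** The disubstituted double bond four carbons from the ketone is cut by a Wittig disconnection into the pentaenynal 13 and the C6 keto phosphonium salt 17 (ylide 18). The ylide carbon is conjugated only with C9'=C10', whose E geometry is held thermodynamically by the acetyl group. The enyne end of 13 is a bystander, since no anion is formed near C9=C10. The forward reaction must be mild enough for the methyl ketone.

**C11=C12 (13 ⇒ 10 + 11).** The corresponding bond on the alkyne side is cut into the C6 enynyl phosphonium salt 10 (ylide 12) and the commercial C10 dialdehyde 11. In 11 each formyl group is activated by the other through the triene, whereas the formyl group of 13 is deactivated by the longer donor polyene, so mono-olefination is favoured without protection. The one ylide of the route that is conjugated with C9=C10 is used here, on a two-step achiral fragment and against the most electrophilic aldehyde, where a geometric impurity can be removed on a small intermediate.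

**End pieces (10 ⇒ 9 ⇒ 8; 17 ⇒ 16 ⇒ 14 + 15).** Salt 10 comes from the commercial (E)-enynol 8 through bromide 9; the C9=C10 geometry and the triple bond are bought, not made. Salt 17 comes from the allylic chloride 16, itself the Wittig product of chloroacetaldehyde 14 and the stabilised ylide 15, which sets C9'=C10' as E.

## Roads not taken

Alternative 1: the obvious cut is C11=C12 with the ring in place. The forward key step is a Wittig reaction of the ring-bearing C15 salt {(2E)-5-[(4R)-4-hydroxy-2,6,6-trimethylcyclohex-1-en-1-yl]-3-methylpent-2-en-4-yn-1-yl}triphenylphosphonium bromide A1 (from 7 and 8) with the C16 keto-aldehyde (2E,4E,6E,8E,10E)-2,7,11-trimethyl-12-oxotrideca-2,4,6,8,10-pentaenal A2 (from 11 and 17). The ylide carbon of A1 is conjugated with C9=C10 and the charge at C9 is propargylic, so the C9–C10 bond order drops in the fragment that carries the stereocentre and the most steps. Any 9Z material formed there goes to the end and cannot be equilibrated away. The ring also has to pass three more operations, and the target is released under base next to its own enolisable ketone. In the chosen plan the same hazard is confined to ylide 12 on a cheap C6 piece, and the ring meets the chain only in a neutral, stereoretentive step.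

Alternative 2: use the hidden symmetry that a methyl ketone is a hydrated ethynyl group. Double Wittig reaction of 11 with two equivalents of 10 would give the C2h-symmetric diyne (3E,5E,7E,9E,11E,13E,15E)-3,7,12,16-tetramethyloctadeca-3,5,7,9,11,13,15-heptaene-1,17-diyne A3. Mono-Sonogashira coupling with 7 would give the ring-capped diyne (1R)-3,5,5-trimethyl-4-[(3E,5E,7E,9E,11E,13E,15E)-3,7,12,16-tetramethyloctadeca-3,5,7,9,11,13,15-heptaene-1,17-diyn-1-yl]cyclohex-3-en-1-ol A4, and Markovnikov hydration of its terminal alkyne would give 20. The two alkyne termini of A3 are remote and equivalent and do not deactivate each other, so the mono-coupling is statistical. The hydration needs a π-acid on a heptaene whose cationic intermediate is delocalised over many carbons, so water can add at several vinylogous sites, and a second triple bond is present. The gain is one step, against two unselective operations at the end.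

Alternative 3: cut C10–C11 (sp2–sp2) and make C9=C10 by carbometalation. Sonogashira coupling of 7 with a butadiyne equivalent would give the ring diyne (1R)-4-(buta-1,3-diyn-1-yl)-3,5,5-trimethylcyclohex-3-en-1-ol A5. Zr-catalysed methylalumination of its terminal triple bond (syn addition, methyl to C9) and iodinolysis would give the iodoenyne (1R)-4-[(3E)-4-iodo-3-methylbut-3-en-1-yn-1-yl]-3,5,5-trimethylcyclohex-3-en-1-ol A6. Suzuki coupling with the hexaenyl boronate (3E,5E,7E,9E,11E,13E)-3,7,12-trimethyl-14-(4,4,5,5-tetramethyl-1,3,2-dioxaborolan-2-yl)tetradeca-3,5,7,9,11,13-hexaen-2-one A7 (from A2 by Takai–Utimoto borylation) would give 20. The geometry at C9 would be set stereospecifically, which is the merit of this plan. Its cost is that the chiral ring passes four more steps, trimethylaluminium meets a hydroxylated substrate, the regiochemistry of carboalumination on a conjugated diyne is not secured, and the chain needs three extra steps. The chosen plan buys the same geometry in 8 and reaches 20 in a shorter longest sequence.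

Key step: step 11

## Route

Step 1
Reactants: 1 ketoisophorone (2,6,6-trimethylcyclohex-2-ene-1,4-dione)
Product: 3 (4R,6R)-4-hydroxy-2,2,6-trimethylcyclohexan-1-one, via (6R)-levodione 2 (not isolated)
Conditions: ene-reductase (Old Yellow Enzyme family), levodione reductase (short-chain ketoreductase), NAD(P)+ (cat.), glucose dehydrogenase, D-glucose, phosphate buffer pH 7, 30 °C
Reagents that add atoms: none
Why: Biocatalytic cascade known on this very substrate: the ene-reductase reduces the activated C=C by trans addition of hydride and a proton to give (6R)-2, and the ketoreductase then reduces the unhindered C4 carbonyl from one face to the (4R)-alcohol, the selectivity coming from the active site. Only this centre (C3 of the target) matters later, because C6 becomes sp2 in step 3.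

Step 2
Reactants: 3 (4R,6R)-4-hydroxy-2,2,6-trimethylcyclohexan-1-one
Product: 4 (4R,6R)-2,2,6-trimethyl-4-[(triethylsilyl)oxy]cyclohexan-1-one
Conditions: TESCl, imidazole, DMF, 0 °C to rt
Reagents that add atoms: chlorotriethylsilane, CC[Si](Cl)(CC)CC
Why: Standard silylation of a secondary alcohol; the hydroxyl must be masked so that it is not sulfonylated in step 3, and a triethylsilyl ether can later be removed under acid too mild to touch a vinyl triflate.

Step 3
Reactants: 4 (4R,6R)-2,2,6-trimethyl-4-[(triethylsilyl)oxy]cyclohexan-1-one
Product: 6 (4R)-2,6,6-trimethyl-4-[(triethylsilyl)oxy]cyclohex-1-en-1-yl trifluoromethanesulfonate, via lithium enolate 5 (not isolated)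
Conditions: LDA, THF, −78 to 0 °C; then PhNTf2, −78 °C to rt
Reagents that add atoms: N-phenylbis(trifluoromethanesulfonimide), O=S(=O)(N(c1ccccc1)S(=O)(=O)C(F)(F)F)C(F)(F)F
Why: Enol triflate formation: C2 is quaternary, so only the C6 proton can be removed and O-sulfonylation of enolate 5 should give a single regioisomer while erasing the C6 stereocentre. The silyloxy group is not β to the enolate carbon, so it cannot be eliminated.

Step 4
Reactants: 6 (4R)-2,6,6-trimethyl-4-[(triethylsilyl)oxy]cyclohex-1-en-1-yl trifluoromethanesulfonate
Product: 7 (4R)-4-hydroxy-2,6,6-trimethylcyclohex-1-en-1-yl trifluoromethanesulfonate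
Conditions: PPTS (cat.), MeOH, rt
Reagents that add atoms: none
Why: Acid-catalysed methanolysis of a secondary triethylsilyl ether; the vinyl triflate is inert to mild acid, and freeing the hydroxyl here means that no deprotection follows the key step.

Step 5
Reactants: 8 (2E)-3-methylpent-2-en-4-yn-1-ol
Product: 9 (3E)-5-bromo-3-methylpent-3-en-1-yne
Conditions: PBr3, pyridine (cat.), Et2O, −10 to 0 °C
Reagents that add atoms: phosphorus tribromide, BrP(Br)Br
Why: Conversion of a primary allylic alcohol into the bromide by SN2 displacement of its phosphite ester; at low temperature the conjugated primary bromide should form without allylic transposition and with the bought E geometry intact.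

Step 6
Reactants: 9 (3E)-5-bromo-3-methylpent-3-en-1-yne
Product: 10 tributyl[(2E)-3-methylpent-2-en-4-yn-1-yl]phosphonium bromide
Conditions: PBu3, MeCN, 0 °C to rt, Ar
Reagents that add atoms: tributylphosphine, CCCCP(CCCC)CCCC
Why: SN2 quaternisation of the phosphine by an allylic bromide. Tributyl is chosen over triphenyl because allylic tributylphosphonium ylides are known to give mainly E-olefins and to hold the geometry of the allyl unit better.

Step 7
Reactants: 10 tributyl[(2E)-3-methylpent-2-en-4-yn-1-yl]phosphonium bromide; 11 (2E,4E,6E)-2,7-dimethylocta-2,4,6-trienedial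
Product: 13 (2E,4E,6E,8E,10E)-2,7,11-trimethyltrideca-2,4,6,8,10-pentaen-12-ynal, via enynyl ylide 12 (not isolated)
Conditions: 11 (2.5 equiv), NaOMe (slow addition), CH2Cl2/MeOH, −20 to 0 °C, Ar, dim light
Reagents that add atoms: none
Why: Wittig olefination forming C11=C12: ylide 12 is generated in the presence of excess dialdehyde and trapped at once, which keeps its lifetime and the chance of rotation about C9–C10 small. Each formyl group of 11 is activated by the other while the formyl group of 13 is deactivated by the longer polyene, so mono-olefination should dominate; the new bond should be mainly E and excess 11 is recovered.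

Step 8
Reactants: 14 chloroacetaldehyde; 15 3-(triphenyl-λ5-phosphanylidene)butan-2-one
Product: 16 (3E)-5-chloro-3-methylpent-3-en-2-one
Conditions: aq. ClCH2CHO (excess), CH2Cl2, rt
Reagents that add atoms: none
Why: Wittig reaction of an α-branched, acyl-stabilised ylide with a reactive aldehyde, which should give the trisubstituted enone with the acetyl group trans to CH2Cl (the C9'=C10' geometry of the target). Excess aldehyde consumes the ylide before it can be alkylated by the product.

Step 9
Reactants: 16 (3E)-5-chloro-3-methylpent-3-en-2-one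
Product: 17 tributyl[(2E)-3-methyl-4-oxopent-2-en-1-yl]phosphonium chloride
Conditions: PBu3, MeCN, 0 °C to rt, Ar
Reagents that add atoms: tributylphosphine, CCCCP(CCCC)CCCC
Why: SN2 quaternisation at the primary allylic chloride; any conjugate addition of the phosphine to the β-substituted enone is reversible and leads back to the stable salt.

Step 10
Reactants: 13 (2E,4E,6E,8E,10E)-2,7,11-trimethyltrideca-2,4,6,8,10-pentaen-12-ynal; 17 tributyl[(2E)-3-methyl-4-oxopent-2-en-1-yl]phosphonium chloride
Product: 19 (3E,5E,7E,9E,11E,13E,15E)-3,7,12,16-tetramethyloctadeca-3,5,7,9,11,13,15-heptaen-17-yn-2-one, via ketodienyl ylide 18 (not isolated)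
Conditions: NaOMe, CH2Cl2/MeOH, 0 °C to rt, Ar, dim light
Reagents that add atoms: none
Why: Wittig olefination forming C11'=C12' with the vinylogous acyl-stabilised ylide 18, which needs only a mild base and reacts through its α-carbon to give the linear polyene, mainly E. No anion is conjugated with C9=C10 of 13, and the C9'=C10' geometry is held thermodynamically by the acetyl group.

Step 11
Reactants: 19 (3E,5E,7E,9E,11E,13E,15E)-3,7,12,16-tetramethyloctadeca-3,5,7,9,11,13,15-heptaen-17-yn-2-one; 7 (4R)-4-hydroxy-2,6,6-trimethylcyclohex-1-en-1-yl trifluoromethanesulfonate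
Product: 20 (3E,5E,7E,9E,11E,13E,15E)-18-[(4R)-4-hydroxy-2,6,6-trimethylcyclohex-1-en-1-yl]-3,7,12,16-tetramethyloctadeca-3,5,7,9,11,13,15-heptaen-17-yn-2-one
Conditions: Pd(PPh3)4 (cat.), CuI (cat.), i-Pr2NH, degassed THF, rt, Ar, dim light; 7 in slight excess, 19 added slowly
Reagents that add atoms: none
Why: Sonogashira coupling: Pd(0) adds oxidatively to the C6–OTf bond of 7, CuI and the amine turn the terminal alkyne of 19 into a copper acetylide, and transmetalation followed by reductive elimination forms the C6–C7 bond. The closest known reaction type is the Pd/Cu coupling of 2,6,6-trimethylcyclohex-1-enyl triflates with terminal enynes, which tolerates both flanking substituents because the incoming carbon is linear. No ring is closed and no stereocentre is formed; C3 is a spectator and keeps the (R) configuration set in step 1. All seven double bonds were fixed in 19 and none takes part: no carbanion, ylide or π-allyl species conjugated with C9=C10 arises, so the E geometry next to the alkyne should be retained. The selectivity needed is cross-coupling over oxidative homocoupling of the acetylide, secured by rigorous exclusion of oxygen, a small excess of 7 and slow addition of 19. The free hydroxyl, the methyl ketone and the polyene are inert to Pd(0), CuI and a hindered secondary amine at room temperature, so the target is released without deprotection. Regiochemistry of the ring double bond is not at stake, since the quaternary C1 allowed only one enol triflate in step 3.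

## Compound list

1 | ketoisophorone (2,6,6-trimethylcyclohex-2-ene-1,4-dione) | CC1=CC(=O)CC(C)(C)C1=O | starting material
2 | (6R)-levodione [(6R)-2,2,6-trimethylcyclohexane-1,4-dione] | O=C1[C@H](C)CC(=O)CC1(C)C | intermediate (not isolated)
3 | (4R,6R)-4-hydroxy-2,2,6-trimethylcyclohexan-1-one | O=C1[C@H](C)C[C@@H](O)CC1(C)C | intermediate
4 | (4R,6R)-2,2,6-trimethyl-4-[(triethylsilyl)oxy]cyclohexan-1-one | O=C1[C@H](C)C[C@@H](O[Si](CC)(CC)CC)CC1(C)C | intermediate
5 | lithium (4R)-2,6,6-trimethyl-4-[(triethylsilyl)oxy]cyclohex-1-en-1-olate | [Li+].[O-]C1=C(C)C[C@@H](O[Si](CC)(CC)CC)CC1(C)C | intermediate (not isolated)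
6 | (4R)-2,6,6-trimethyl-4-[(triethylsilyl)oxy]cyclohex-1-en-1-yl trifluoromethanesulfonate | FC(F)(F)S(=O)(=O)OC1=C(C)C[C@@H](O[Si](CC)(CC)CC)CC1(C)C | intermediate
7 | (4R)-4-hydroxy-2,6,6-trimethylcyclohex-1-en-1-yl trifluoromethanesulfonate | FC(F)(F)S(=O)(=O)OC1=C(C)C[C@@H](O)CC1(C)C | intermediate
8 | (2E)-3-methylpent-2-en-4-yn-1-ol | C#C/C(C)=C/CO | starting material
9 | (3E)-5-bromo-3-methylpent-3-en-1-yne | C#C/C(C)=C/CBr | intermediate
10 | tributyl[(2E)-3-methylpent-2-en-4-yn-1-yl]phosphonium bromide | C#C/C(C)=C/C[P+](CCCC)(CCCC)CCCC.[Br-] | intermediate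
11 | (2E,4E,6E)-2,7-dimethylocta-2,4,6-trienedial | O=C/C(C)=C/C=C/C=C(\C)C=O | starting material
12 | tributyl[(2E)-3-methylpent-2-en-4-yn-1-ylidene]-λ5-phosphane (enynyl ylide) | C#C/C(C)=C/C=P(CCCC)(CCCC)CCCC | intermediate (not isolated)
13 | (2E,4E,6E,8E,10E)-2,7,11-trimethyltrideca-2,4,6,8,10-pentaen-12-ynal | O=C/C(C)=C/C=C/C=C(C)/C=C/C=C(\C)C#C | intermediate
14 | chloroacetaldehyde | ClCC=O | starting material
15 | 3-(triphenyl-λ5-phosphanylidene)butan-2-one | CC(=O)C(C)=P(c1ccccc1)(c1ccccc1)c1ccccc1 | starting material
16 | (3E)-5-chloro-3-methylpent-3-en-2-one | CC(=O)/C(C)=C/CCl | intermediate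
17 | tributyl[(2E)-3-methyl-4-oxopent-2-en-1-yl]phosphonium chloride | CC(=O)/C(C)=C/C[P+](CCCC)(CCCC)CCCC.[Cl-] | intermediate
18 | (3E)-3-methyl-5-(tributyl-λ5-phosphanylidene)pent-3-en-2-one (ketodienyl ylide) | CC(=O)/C(C)=C/C=P(CCCC)(CCCC)CCCC | intermediate (not isolated)
19 | (3E,5E,7E,9E,11E,13E,15E)-3,7,12,16-tetramethyloctadeca-3,5,7,9,11,13,15-heptaen-17-yn-2-one | CC(=O)/C(C)=C/C=C/C(C)=C/C=C/C=C(C)/C=C/C=C(\C)C#C | intermediate
20 | (3E,5E,7E,9E,11E,13E,15E)-18-[(4R)-4-hydroxy-2,6,6-trimethylcyclohex-1-en-1-yl]-3,7,12,16-tetramethyloctadeca-3,5,7,9,11,13,15-heptaen-17-yn-2-one | CC(=O)/C(C)=C/C=C/C(C)=C/C=C/C=C(C)/C=C/C=C(\C)C#CC1=C(C)C[C@@H](O)CC1(C)C | target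

## Step count and risks

Total step count: 11. Longest linear sequence: 5 steps (1 → 3 → 4 → 6 → 7 → 20, or 8 → 9 → 10 → 13 → 19 → 20).

**Step 11 (key step).** What may go wrong is oxidative homocoupling of the copper acetylide of 19 outrunning a slow transmetalation at the hindered C6–Pd centre, and gradual loss of the heptaene during a long exposure to Pd, Cu and amine. The fallback joins the ring to the small alkyne and finishes the chain by olefination. It sets out from 7 and comes back at 20:
- Sonogashira coupling of 7 with 8 under the step 11 conditions should give the diol (1R)-4-[(3E)-5-hydroxy-3-methylpent-3-en-1-yn-1-yl]-3,5,5-trimethylcyclohex-3-en-1-ol F1.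
- Tributylphosphine hydrobromide ionises only the allylic hydroxyl of F1 and gives the salt tributyl{(2E)-5-[(4R)-4-hydroxy-2,6,6-trimethylcyclohex-1-en-1-yl]-3-methylpent-2-en-4-yn-1-yl}phosphonium bromide F2.
- Wittig reaction of F2 with excess 11 (step 7 conditions) gives the aldehyde (2E,4E,6E,8E,10E)-13-[(4R)-4-hydroxy-2,6,6-trimethylcyclohex-1-en-1-yl]-2,7,11-trimethyltrideca-2,4,6,8,10-pentaen-12-ynal F3.
- Wittig reaction of F3 with 17 (step 10 conditions) gives 20.

**Step 7.** What may go wrong is rotation about C9–C10 in the allylic, propargylic ylide 12 (loss of the E geometry), olefination at both formyl groups of 11, and formation of some 11Z bond. The fallback inverts the polarity so that C11 is the aldehyde and no carbanion is conjugated with C9=C10. It sets out from 8, 11 and 17 and comes back at 19, bypassing 13: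
- MnO2 oxidation of 8 gives (2E)-3-methylpent-2-en-4-ynal F4.
- Mono-reduction of 11 (NaBH4 in deficiency, EtOH, −20 °C) gives (2E,4E,6E)-8-hydroxy-2,7-dimethylocta-2,4,6-trienal F5.
- Wittig reaction of F5 with 17 (step 10 conditions) gives (3E,5E,7E,9E,11E)-13-hydroxy-3,7,12-trimethyltrideca-3,5,7,9,11-pentaen-2-one F6.
- Tributylphosphine hydrobromide converts F6 into tributyl[(2E,4E,6E,8E,10E)-2,7,11-trimethyl-12-oxotrideca-2,4,6,8,10-pentaen-1-yl]phosphonium bromide F7.
- Wittig reaction of F7 with F4 (NaOMe, CH2Cl2/MeOH) gives 19.

**Step 10.** What may go wrong is low reactivity of the stabilised ylide 18 towards the deactivated, α-branched polyenal, attack through the γ-carbon of the ylide, and base-induced aldol reactions of the methyl ketone. The fallback builds the ketone end from a C2 and a C4 phosphonate and makes C9'=C10' last. It sets out from 13 and comes back at 19: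
- Horner–Wadsworth–Emmons reaction of 13 with diethyl (cyanomethyl)phosphonate (NaH, THF, 0 °C) gives (2E,4E,6E,8E,10E,12E)-4,9,13-trimethylpentadeca-2,4,6,8,10,12-hexaen-14-ynenitrile F8.
- DIBAL-H reduction (toluene, −78 °C) and mild hydrolysis give (2E,4E,6E,8E,10E,12E)-4,9,13-trimethylpentadeca-2,4,6,8,10,12-hexaen-14-ynal F9.
- Horner–Wadsworth–Emmons reaction of F9 with diethyl (3-oxobutan-2-yl)phosphonate (Ba(OH)2, THF/H2O, rt) gives 19.

**Step 1.** What may go wrong is loss of the order of events between the two enzymes (carbonyl reduction before C=C reduction) or insufficient facial selectivity at C4 if the specific ketoreductase has to be replaced by another. The fallback sets the centre chemically and uses the fact that the second centre is erased. It sets out from 1 and comes back at 6: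
- Ru–TsDPEN-catalysed asymmetric transfer hydrogenation (HCO2H/Et3N) of the unhindered C4 carbonyl of 1, with the catalyst enantiomer that delivers the (4S)-alcohol, gives (4S)-4-hydroxy-2,6,6-trimethylcyclohex-2-en-1-one F10. The descriptor changes but the spatial arrangement is that of 3.
- Hydrogenation of the C=C bond (H2, Raney Ni, EtOH) gives 3 together with its C6 epimer (4R,6S)-4-hydroxy-2,2,6-trimethylcyclohexan-1-one F11.
- Silylation of the mixture as in step 2 gives 4 and (4R,6S)-2,2,6-trimethyl-4-[(triethylsilyl)oxy]cyclohexan-1-one F12.
- Step 3 converts both into the same enolate 5 and triflate 6.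

## Further compounds

F1 | step 11 | (1R)-4-[(3E)-5-hydroxy-3-methylpent-3-en-1-yn-1-yl]-3,5,5-trimethylcyclohex-3-en-1-ol | OC/C=C(\C)C#CC1=C(C)C[C@@H](O)CC1(C)C
F2 | step 11 | tributyl{(2E)-5-[(4R)-4-hydroxy-2,6,6-trimethylcyclohex-1-en-1-yl]-3-methylpent-2-en-4-yn-1-yl}phosphonium bromide | CCCC[P+](CCCC)(CCCC)C/C=C(\C)C#CC1=C(C)C[C@@H](O)CC1(C)C.[Br-]
F3 | step 11 | (2E,4E,6E,8E,10E)-13-[(4R)-4-hydroxy-2,6,6-trimethylcyclohex-1-en-1-yl]-2,7,11-trimethyltrideca-2,4,6,8,10-pentaen-12-ynal | O=C/C(C)=C/C=C/C=C(C)/C=C/C=C(\C)C#CC1=C(C)C[C@@H](O)CC1(C)C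
F4 | step 7 | (2E)-3-methylpent-2-en-4-ynal | C#C/C(C)=C/C=O
F5 | step 7 | (2E,4E,6E)-8-hydroxy-2,7-dimethylocta-2,4,6-trienal | O=C/C(C)=C/C=C/C=C(\C)CO
F6 | step 7 | (3E,5E,7E,9E,11E)-13-hydroxy-3,7,12-trimethyltrideca-3,5,7,9,11-pentaen-2-one | CC(=O)/C(C)=C/C=C/C(C)=C/C=C/C=C(C)/CO
F7 | step 7 | tributyl[(2E,4E,6E,8E,10E)-2,7,11-trimethyl-12-oxotrideca-2,4,6,8,10-pentaen-1-yl]phosphonium bromide | CC(=O)/C(C)=C/C=C/C(C)=C/C=C/C=C(C)/C[P+](CCCC)(CCCC)CCCC.[Br-]
F8 | step 10 | (2E,4E,6E,8E,10E,12E)-4,9,13-trimethylpentadeca-2,4,6,8,10,12-hexaen-14-ynenitrile | N#C/C=C/C(C)=C/C=C/C=C(C)/C=C/C=C(\C)C#C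
F9 | step 10 | (2E,4E,6E,8E,10E,12E)-4,9,13-trimethylpentadeca-2,4,6,8,10,12-hexaen-14-ynal | O=C/C=C/C(C)=C/C=C/C=C(C)/C=C/C=C(\C)C#C
F10 | step 1 | (4S)-4-hydroxy-2,6,6-trimethylcyclohex-2-en-1-one | O=C1C(C)=C[C@@H](O)CC1(C)C
F11 | step 1 | (4R,6S)-4-hydroxy-2,2,6-trimethylcyclohexan-1-one | O=C1[C@@H](C)C[C@@H](O)CC1(C)C
F12 | step 1 | (4R,6S)-2,2,6-trimethyl-4-[(triethylsilyl)oxy]cyclohexan-1-one | O=C1[C@@H](C)C[C@@H](O[Si](CC)(CC)CC)CC1(C)C
A1 | alternative 1 | {(2E)-5-[(4R)-4-hydroxy-2,6,6-trimethylcyclohex-1-en-1-yl]-3-methylpent-2-en-4-yn-1-yl}triphenylphosphonium bromide | [Br-].c1ccccc1[P+](c1ccccc1)(c1ccccc1)C/C=C(\C)C#CC1=C(C)C[C@@H](O)CC1(C)C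
A2 | alternative 1 | (2E,4E,6E,8E,10E)-2,7,11-trimethyl-12-oxotrideca-2,4,6,8,10-pentaenal | CC(=O)/C(C)=C/C=C/C(C)=C/C=C/C=C(C)/C=O
A3 | alternative 2 | (3E,5E,7E,9E,11E,13E,15E)-3,7,12,16-tetramethyloctadeca-3,5,7,9,11,13,15-heptaene-1,17-diyne | C#C/C(C)=C/C=C/C(C)=C/C=C/C=C(C)/C=C/C=C(\C)C#C
A4 | alternative 2 | (1R)-3,5,5-trimethyl-4-[(3E,5E,7E,9E,11E,13E,15E)-3,7,12,16-tetramethyloctadeca-3,5,7,9,11,13,15-heptaene-1,17-diyn-1-yl]cyclohex-3-en-1-ol | C#C/C(C)=C/C=C/C(C)=C/C=C/C=C(C)/C=C/C=C(\C)C#CC1=C(C)C[C@@H](O)CC1(C)C
A5 | alternative 3 | (1R)-4-(buta-1,3-diyn-1-yl)-3,5,5-trimethylcyclohex-3-en-1-ol | C#CC#CC1=C(C)C[C@@H](O)CC1(C)C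
A6 | alternative 3 | (1R)-4-[(3E)-4-iodo-3-methylbut-3-en-1-yn-1-yl]-3,5,5-trimethylcyclohex-3-en-1-ol | I/C=C(\C)C#CC1=C(C)C[C@@H](O)CC1(C)C
A7 | alternative 3 | (3E,5E,7E,9E,11E,13E)-3,7,12-trimethyl-14-(4,4,5,5-tetramethyl-1,3,2-dioxaborolan-2-yl)tetradeca-3,5,7,9,11,13-hexaen-2-one | CC(=O)/C(C)=C/C=C/C(C)=C/C=C/C=C(C)/C=C/B1OC(C)(C)C(C)(C)O1
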